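## The problem

Mururin C (25) is a fully aromatic 2-arylbenzofuran whose core (ring A the benzo ring, ring C the furan ring) carries a methoxy group at C7, a 3-hydroxypropyl chain at C5, a formyl group at C3 and the pendant aryl ring B at C2. It has no stereocentre, so the task is one of regiocontrol on two highly substituted benzene rings and a fully substituted furan; the only geometric element that matters is the alkene geometry of an acyclic precursor. Ring B is a 3,4-dihydroxy-5-methoxyphenyl ring and not a syringyl ring, so its two phenols must be distinguished from its single methyl ether from the start, and the aryl–aryl bond must sit para to the central oxygen. The free catechol is sensitive to air and base, the C3 aldehyde is incompatible with organometallic and hydride reagents, and the primary alcohol reacts with chloroiminium reagents. The aldehyde must therefore come late and all three hydroxyls must stay masked until the last step. Before ring A exists, the furan is acid-sensitive. The feature that opens the synthesis is the 1,3-relationship in ring A between the C7 oxygen, which sits next to the ring-fusion carbon C7a, and the C5 carbon substituent. This is the pattern produced when an arylidene-succinic half-ester closes onto the alpha carbon of a 3-substituted furan: the carboxyl carbon becomes C7 and the ester-bearing carbon becomes C5.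

## Retrosynthesis

**25 from 24.** The three O–benzyl bonds are cut last. Benzyl is chosen for the chain hydroxyl and both ring B phenols because it survives butyllithium at low temperature, palladium coupling and the chloroiminium electrophile. A primary silyl ether is at risk of being converted to a formate by the chloroiminium salt, and acetal groups are at risk from POCl3. The forward step must remove two aryl benzyl ethers and one alkyl benzyl ether while sparing two aryl methyl ethers and the aldehyde.

**24 from 22.** The C3–CHO bond is cut. The formyl group cannot be carried through the organometallic arylation, and C3 of a 2-arylbenzofuran is the beta carbon of an enol ether, the most nucleophilic site of 22. The forward Vilsmeier–Haack reaction, which passes through iminium salt 23, has to prefer C3 over the free positions of the trioxygenated ring B and of ring A.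

**22 from 15 and 19.** The C2–C1' bond is cut. This splits the molecule into two fragments of similar size and uses the most acidic C–H bond of benzofuran 15 (C2–H) as the handle. Forming the furan ring instead (O1–C2) would mean building ring C onto a benzene and would abandon the furan-based construction of ring A. The forward step is C2 lithiation to 20, transmetalation to zinc reagent 21 and Negishi coupling with bromide 19.

**19 from 18 from 16.** Ring B is traced back through two O-benzylations to catechol 18, and 18 through a Dakin oxidation (by way of formate 17) to 5-bromo-2-hydroxy-3-methoxybenzaldehyde (16). In 16 the bromine is already para to the phenol and the formyl group sits where the second hydroxyl is needed. A syringol-type bromide, with two methoxy groups flanking one hydroxyl, would give the wrong oxygenation pattern and is not used.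

**15 from 8 through 14, 13, 12 and 9, with 10.** The O–benzyl bond of the chain is cut to alcohol 14, which comes from ester 13, and the chain is then shortened by two carbons at the alkene of 12. Compound 12 comes from benzylic alcohol 9 and ylide 10 by oxidation and Wittig olefination through aldehyde 11, and 9 comes from ester 8. A cross-coupling at C5 is not available because the annulation delivers an ester at C5, not a halide. The forward sequence needs two hydride reductions and one hydrogenation that leaves the furan double bond alone.

**8 from 6.** The C7 acetate is exchanged for a methyl ether by way of phenol 7. This is a protecting-group-level change with no skeletal consequence.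

**6 from 3.** The C7–C7a bond is cut and ring A is opened to the (E)-half-ester 3, a furan with one acyclic side chain. This cut is preferred because the ring closure, which runs through mixed anhydride 4 and ring A ketone 5, places oxygen at C7 and the ester at C5 by construction, with no directing-group chemistry on a benzene. The forward reaction must acylate the furan alpha carbon and not the beta carbon.

**3 from 1 and 2.** The alkene of 3 (the future C4–C5 bond) is cut by a Stobbe condensation to furan-3-carbaldehyde (1) and diethyl succinate (2), two bulk chemicals. The forward step must give the E-isomer, in which the acid arm is cis to the furan.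

## Roads not taken

Alternative 1: The C2–C1' and C3–CHO bonds are cut together. In the forward key step, silyl ether A3, the silyl counterpart of 15, would be lithiated at C2 and added to ring B pinacol boronate A2. Attack of a dimethoxycarbenium salt at C3 of the ate complex would trigger a 1,2-shift of ring B from boron to C2, giving the 2-boryl-2,3-dihydrobenzofuran A1 with aryl and acetal trans. Two bonds form in one operation, and the position of the formyl carbon is fixed by the mechanism and not by the innate selectivity of an electrophilic substitution; in this respect the road is better than the chosen Vilsmeier–Haack step. Its weak point is that the electrophile-induced shift dearomatises ring C. A1 must then be oxidised at the C–B bond, dehydrated and hydrolysed at the acetal to reach the oxidation pattern of 24, so the step saving over the Negishi/formylation pair is small or nil. The ate complex can also lose ring B or protodeboronate, and the silyl ether is exposed to a carbenium tetrafluoroborate. This road does not address ring A at all: A3 would still have to be made, most simply by the annulation chosen here. The chosen plan sets two separately reliable classical steps against the better regiochemical guarantee of A1.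

Alternative 2: The O1–C2 and C3–C(formyl) bonds are cut. In the forward key step, PtCl2 (divalent platinum) would activate diarylalkyne A5; the MOM-bearing oxygen would add to close ring C, and the methoxymethyl group would migrate to C3 to give 3-(methoxymethyl)benzofuran A4. The furan ring and the C3 carbon are installed in one atom-economical catalytic step, C3 is placed without ambiguity, and the two benzene fragments are joined convergently through an alkyne. In convergence and C3 regiocontrol this road is at least as good as the chosen one. Its weak points are that A5 needs a pentasubstituted ring A benzene with an ortho-alkynyl protected phenol and the three-carbon chain, so the chain homologation is not avoided, and that A4 sits at the CH2OMe oxidation level. A benzylic ether must then be oxidised to the aldehyde 24 in the presence of three benzyl ethers and two electron-rich rings. The chosen plan has the longer linear sequence. Against that, it assembles ring A from two commodity chemicals with the substitution pattern fixed by construction, it has no late oxidation-state change at C3 competing with the benzyl ethers, and every step is a classical transformation.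

Alternative 3: The C5–C6 bond of ring A is cut. In the forward key step, the 2-(1-siloxyvinyl)-3-alkenylfuran A7 would be heated so that the hexatriene closes in a six-electron electrocyclisation, and DDQ in the same flask would dehydrogenate the product to benzofuran silyl ether A6. Ring A forms with the complete, protected side chain already in place, so the five-step ester-to-propyl-ether adjustment of the chosen route is avoided; A6 is two steps (desilylation, methylation) away from 15. In chain economy this road is better. Its weak points are that A7 is a 2,3-disubstituted furan needing a regiocontrolled C2 acylation next to the alkenyl group and carrying a hydrolytically labile silyl enol ether. The ring closure uses the furan C2=C3 bond as the central alkene and therefore needs high temperature, and DDQ can oxidise the silyl enol ether or the benzylic ether in competition with the aromatisation. The chosen closure is driven irreversibly by formation of a phenol acetate and belongs to a long-established reaction class for heteroaryl half-esters; it pays for this with a longer chain elaboration.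

Key step: step 2

## Route

Assumption: compounds 1, 2, 10 and 16 are taken as commercially available. Benzofuran numbering O1, C2, C3, C3a, C4 to C7, C7a is used throughout.

Step 1
Reactants: 1 furan-3-carbaldehyde; 2 diethyl succinate
Product: 3 (E)-3-(ethoxycarbonyl)-4-(furan-3-yl)but-3-enoic acid
Conditions: t-BuOK, t-BuOH, reflux; then aq. HCl
Reagents that add atoms: none
Why: Stobbe condensation; the succinate enolate adds to the non-enolisable aldehyde, the aldolate lactonises with loss of ethoxide, and base-induced ring opening of the paraconic ester should give the half-ester with the furan trans to the ester, as is usual for aromatic aldehydes.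

Step 2
Reactants: 3 (E)-3-(ethoxycarbonyl)-4-(furan-3-yl)but-3-enoic acid
Product: 6 ethyl 7-acetoxybenzofuran-5-carboxylate, via mixed acetic anhydride 4 (not isolated), via 7-oxo-6,7-dihydrobenzofuran ester 5 (not isolated)
Conditions: Ac2O, NaOAc, reflux (about 140 °C)
Reagents that add atoms: acetic anhydride, CC(=O)OC(C)=O
Why: Stobbe half-ester benzannulation. Ac2O converts the acid of 3 into mixed anhydride 4, which under acetate catalysis reacts either as an acylium equivalent or, after loss of acetic acid, as a dienylketene. The activated carboxyl carbon bonds to the furan alpha carbon, forming C7–C7a and closing ring A in a six-membered mode (6-exo-trig at the acyl carbon in the Friedel–Crafts picture, or a six-electron electrocyclisation of the ketene with the furan C2=C3 bond as the central alkene). Rearomatisation of the furan leaves the ring A ketone 5, whose C6 proton is removed by acetate; the aromatic oxyanion so formed is acetylated by Ac2O in the same flask, so ring A emerges as aryl acetate 6 and the closure is irreversible. No stereocentre is formed. The step needs site selectivity for the furan alpha carbon (future C7a) over the furan beta carbon, and this is secured by the innate alpha reactivity of furan, whose sigma complex is stabilised by the ring oxygen, and by the E-geometry of 3, which holds the CH2CO2H arm cis to the furan. The closest known reaction type is the Ac2O/NaOAc cyclisation of aryl and heteroaryl Stobbe half-esters to acetoxy-substituted naphthoates and benzo-fused heteroarene esters.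

Step 3
Reactants: 6 ethyl 7-acetoxybenzofuran-5-carboxylate
Product: 8 ethyl 7-methoxybenzofuran-5-carboxylate, via ethyl 7-hydroxybenzofuran-5-carboxylate 7 (not isolated)
Conditions: K2CO3, EtOH, rt; then evaporate, MeI, K2CO3, DMF, rt
Reagents that add atoms: iodomethane, CI
Why: Ethanolysis of the aryl acetate releases phenol 7 (ethanol keeps the ethyl ester unchanged), and Williamson methylation of its phenoxide follows without isolation; the aryl ester and the benzofuran are inert to carbonate.

Step 4
Reactants: 8 ethyl 7-methoxybenzofuran-5-carboxylate
Product: 9 (7-methoxybenzofuran-5-yl)methanol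
Conditions: LiAlH4, THF, 0 °C
Reagents that add atoms: none
Why: Hydride reduction of an aryl ester to the benzylic alcohol; the aryl methyl ether and the benzofuran do not react with LiAlH4 at 0 °C.

Step 5
Reactants: 9 (7-methoxybenzofuran-5-yl)methanol; 10 ethyl (triphenylphosphoranylidene)acetate
Product: 12 ethyl (E)-3-(7-methoxybenzofuran-5-yl)prop-2-enoate, via 7-methoxybenzofuran-5-carbaldehyde 11 (not isolated)
Conditions: MnO2 (excess), 10, CH2Cl2, reflux
Reagents that add atoms: none
Why: Tandem benzylic oxidation and Wittig olefination; MnO2 oxidises the activated benzylic alcohol to aldehyde 11, which is trapped as it forms by the stabilised ylide, and stabilised ylides give the E-alkene.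

Step 6
Reactants: 12 ethyl (E)-3-(7-methoxybenzofuran-5-yl)prop-2-enoate
Product: 13 ethyl 3-(7-methoxybenzofuran-5-yl)propanoate
Conditions: H2 (1 atm), Pd/C, EtOAc, rt, stopped after one equivalent of H2
Reagents that add atoms: none
Why: Catalytic hydrogenation of a conjugated disubstituted alkene, which should be much faster than saturation of the aromatic furan C2=C3 bond at ambient pressure in a neutral solvent.

Step 7
Reactants: 13 ethyl 3-(7-methoxybenzofuran-5-yl)propanoate
Product: 14 3-(7-methoxybenzofuran-5-yl)propan-1-ol
Conditions: LiAlH4, THF, 0 °C
Reagents that add atoms: none
Why: Hydride reduction of an aliphatic ester to the primary alcohol; no other reducible group is present.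

Step 8
Reactants: 14 3-(7-methoxybenzofuran-5-yl)propan-1-ol
Product: 15 5-[3-(benzyloxy)propyl]-7-methoxybenzofuran
Conditions: NaH, BnBr, n-Bu4NI (cat.), THF, 0 °C to rt
Reagents that add atoms: benzyl bromide, BrCc1ccccc1
Why: Williamson ether synthesis on a primary alkoxide; the benzyl ether is chosen because it withstands the later lithiation at −78 °C, the palladium coupling and the chloroiminium reagent.

Step 9
Reactants: 16 5-bromo-2-hydroxy-3-methoxybenzaldehyde
Product: 18 5-bromo-3-methoxybenzene-1,2-diol, via aryl formate 17 (not isolated)
Conditions: H2O2, aq. NaOH, 0 °C to rt, under N2; then aq. HCl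
Reagents that add atoms: hydrogen peroxide, OO
Why: Dakin oxidation; hydroperoxide adds to the ortho-hydroxy aldehyde, the electron-rich aryl group migrates to oxygen to give formate 17, and this is saponified in the same flask, so the formyl carbon is replaced by the second phenol of the catechol.

Step 10
Reactants: 18 5-bromo-3-methoxybenzene-1,2-diol
Product: 19 1,2-bis(benzyloxy)-5-bromo-3-methoxybenzene
Conditions: BnBr, K2CO3, DMF, 60 °C, under N2
Reagents that add atoms: benzyl bromide, BrCc1ccccc1
Why: Double Williamson benzylation of the catechol; this fixes the distinction between the two future free phenols and the methyl ether of ring B.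

Step 11
Reactants: 15 5-[3-(benzyloxy)propyl]-7-methoxybenzofuran; 19 1,2-bis(benzyloxy)-5-bromo-3-methoxybenzene
Product: 22 2-[3,4-bis(benzyloxy)-5-methoxyphenyl]-5-[3-(benzyloxy)propyl]-7-methoxybenzofuran, via 2-lithiobenzofuran 20 (not isolated), via 2-benzofuranylzinc chloride 21 (not isolated)
Conditions: n-BuLi, THF, −78 °C; ZnCl2, −78 °C to rt; then 19, Pd(OAc)2, SPhos (cat.), 60 °C
Reagents that add atoms: none
Why: Deprotonation at C2, the most acidic C–H of a benzofuran, transmetalation to zinc and Negishi coupling; the electron-rich dialkylbiarylphosphine ligand is chosen to speed oxidative addition into the electron-rich bromide 19.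

Step 12
Reactants: 22 2-[3,4-bis(benzyloxy)-5-methoxyphenyl]-5-[3-(benzyloxy)propyl]-7-methoxybenzofuran
Product: 24 2-[3,4-bis(benzyloxy)-5-methoxyphenyl]-5-[3-(benzyloxy)propyl]-7-methoxybenzofuran-3-carbaldehyde, via C3 iminium chloride 23 (not isolated)
Conditions: POCl3, DMF, 0 to 60 °C; then aq. NaOAc
Reagents that add atoms: N,N-dimethylformamide, CN(C)C=O; water, O
Why: Vilsmeier–Haack formylation; the chloroiminium ion is a weak electrophile that should select C3, the enol-ether beta carbon of the 2-arylbenzofuran, over the hindered ring B positions, and iminium salt 23 is hydrolysed to the aldehyde on work-up.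

Step 13
Reactants: 24 2-[3,4-bis(benzyloxy)-5-methoxyphenyl]-5-[3-(benzyloxy)propyl]-7-methoxybenzofuran-3-carbaldehyde
Product: 25 Mururin C, 2-(3,4-dihydroxy-5-methoxyphenyl)-5-(3-hydroxypropyl)-7-methoxybenzofuran-3-carbaldehyde
Conditions: BCl3, C6HMe5, CH2Cl2, −78 to 0 °C; then H2O
Reagents that add atoms: none
Why: Lewis-acid cleavage of benzyl ethers with pentamethylbenzene as a non-basic trap for the benzyl cation; at low temperature BCl3 should cleave benzyl ethers much faster than aryl methyl ethers that have no neighbouring carbonyl group, and the aldehyde is only complexed reversibly.

## Compound list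

1 | furan-3-carbaldehyde (3-furaldehyde) | O=Cc1ccoc1 | starting material
2 | diethyl succinate | CCOC(=O)CCC(=O)OCC | starting material
3 | (E)-3-(ethoxycarbonyl)-4-(furan-3-yl)but-3-enoic acid | OC(=O)C/C(=C\c1ccoc1)C(=O)OCC | intermediate
4 | acetic (E)-3-(ethoxycarbonyl)-4-(furan-3-yl)but-3-enoic anhydride | CC(=O)OC(=O)C/C(=C\c1ccoc1)C(=O)OCC | intermediate
5 | ethyl 7-oxo-6,7-dihydrobenzofuran-5-carboxylate | CCOC(=O)C1=Cc2ccoc2C(=O)C1 | intermediate
6 | ethyl 7-acetoxybenzofuran-5-carboxylate | CCOC(=O)c1cc(OC(C)=O)c2occc2c1 | intermediate
7 | ethyl 7-hydroxybenzofuran-5-carboxylate | CCOC(=O)c1cc(O)c2occc2c1 | intermediate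
8 | ethyl 7-methoxybenzofuran-5-carboxylate | CCOC(=O)c1cc(OC)c2occc2c1 | intermediate
9 | (7-methoxybenzofuran-5-yl)methanol | COc1cc(CO)cc2ccoc12 | intermediate
10 | ethyl (triphenylphosphoranylidene)acetate | CCOC(=O)C=P(c1ccccc1)(c1ccccc1)c1ccccc1 | starting material
11 | 7-methoxybenzofuran-5-carbaldehyde | COc1cc(C=O)cc2ccoc12 | intermediate
12 | ethyl (E)-3-(7-methoxybenzofuran-5-yl)prop-2-enoate | CCOC(=O)/C=C/c1cc(OC)c2occc2c1 | intermediate
13 | ethyl 3-(7-methoxybenzofuran-5-yl)propanoate | CCOC(=O)CCc1cc(OC)c2occc2c1 | intermediate
14 | 3-(7-methoxybenzofuran-5-yl)propan-1-ol | COc1cc(CCCO)cc2ccoc12 | intermediate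
15 | 5-[3-(benzyloxy)propyl]-7-methoxybenzofuran | COc1cc(CCCOCc3ccccc3)cc2ccoc12 | intermediate
16 | 5-bromo-2-hydroxy-3-methoxybenzaldehyde | COc1cc(Br)cc(C=O)c1O | starting material
17 | 5-bromo-2-hydroxy-3-methoxyphenyl formate | COc1cc(Br)cc(OC=O)c1O | intermediate
18 | 5-bromo-3-methoxybenzene-1,2-diol | COc1cc(Br)cc(O)c1O | intermediate
19 | 1,2-bis(benzyloxy)-5-bromo-3-methoxybenzene | COc1cc(Br)cc(OCc2ccccc2)c1OCc1ccccc1 | intermediate
20 | {5-[3-(benzyloxy)propyl]-7-methoxybenzofuran-2-yl}lithium | [Li]c1cc2cc(CCCOCc3ccccc3)cc(OC)c2o1 | intermediate
21 | {5-[3-(benzyloxy)propyl]-7-methoxybenzofuran-2-yl}zinc chloride | Cl[Zn]c1cc2cc(CCCOCc3ccccc3)cc(OC)c2o1 | intermediate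
22 | 2-[3,4-bis(benzyloxy)-5-methoxyphenyl]-5-[3-(benzyloxy)propyl]-7-methoxybenzofuran | COc1cc(-c2cc3cc(CCCOCc4ccccc4)cc(OC)c3o2)cc(OCc2ccccc2)c1OCc1ccccc1 | intermediate
23 | N-({2-[3,4-bis(benzyloxy)-5-methoxyphenyl]-5-[3-(benzyloxy)propyl]-7-methoxybenzofuran-3-yl}methylidene)-N-methylmethanaminium chloride | COc1cc(-c2oc3c(OC)cc(CCCOCc4ccccc4)cc3c2C=[N+](C)C)cc(OCc2ccccc2)c1OCc1ccccc1.[Cl-] | intermediate
24 | 2-[3,4-bis(benzyloxy)-5-methoxyphenyl]-5-[3-(benzyloxy)propyl]-7-methoxybenzofuran-3-carbaldehyde | COc1cc(-c2oc3c(OC)cc(CCCOCc4ccccc4)cc3c2C=O)cc(OCc2ccccc2)c1OCc1ccccc1 | intermediate
25 | Mururin C, 2-(3,4-dihydroxy-5-methoxyphenyl)-5-(3-hydroxypropyl)-7-methoxybenzofuran-3-carbaldehyde | COc1cc(-c2oc3c(OC)cc(CCCO)cc3c2C=O)cc(O)c1O | target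

## Step count and risk

Total step count: 13. Longest linear sequence: 11 steps (steps 1 to 8 and 11 to 13, from furan-3-carbaldehyde). The ring B branch is steps 9 and 10.

**Step 2 (key step).** The most likely failure is thermal or acid-induced degradation of the electron-rich furan in hot acetic anhydride before ring closure. In addition, any half-ester with the wrong alkene geometry cannot reach the furan and is lost. Fallback: starting from 3, the acid would be converted with oxalyl chloride and catalytic DMF into ethyl (E)-4-chloro-2-(furan-3-ylmethylidene)-4-oxobutanoate F1. This would be closed by an intramolecular Friedel–Crafts acylation with SnCl4 in CH2Cl2 at −78 °C, which gives ketone 5 without any acetylating agent. Enolisation of 5 on work-up gives phenol 7, where the route is rejoined; 7 is methylated to 8 as in the second stage of step 3.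

**Step 12.** The chloroiminium ion must attack C3, which is flanked by the C2 aryl group and the peri C4–H. Slow substitution could force higher temperatures, and then site selectivity against the activated ring B positions ortho to the benzofuran could erode. Fallback: starting from 22, bromination with NBS at 0 °C, a small electrophile that reacts fast at the enol-ether carbon, would give 2-[3,4-bis(benzyloxy)-5-methoxyphenyl]-5-[3-(benzyloxy)propyl]-3-bromo-7-methoxybenzofuran F4. Bromine–lithium exchange with n-BuLi at −78 °C and a DMF quench would then place the formyl group through a defined C–Li bond, returning to the route at 24.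

**Step 11.** The risks are protonation of the organometallic by traces of moisture during the zinc transmetalation, and slow oxidative addition to the electron-rich bromide that leaves the zinc reagent to homocouple. Fallback: starting from 15, lithiation and quench with 2-isopropoxy-4,4,5,5-tetramethyl-1,3,2-dioxaborolane would give the isolable 2-{5-[3-(benzyloxy)propyl]-7-methoxybenzofuran-2-yl}-4,4,5,5-tetramethyl-1,3,2-dioxaborolane F3. This can be purified and coupled with 19 under Suzuki–Miyaura conditions (PdCl2(dppf), K3PO4, dioxane/water, 80 °C), returning to the route at 22.

**Step 6.** Over-reduction of the unsubstituted furan C2=C3 bond to the 2,3-dihydrobenzofuran could occur on palladium if the reaction is not stopped in time. Fallback: starting from 9, the alkene is avoided altogether. PBr3 would give 5-(bromomethyl)-7-methoxybenzofuran F2, and alkylation of the lithium enolate of ethyl acetate (LiN(i-Pr)2, THF, −78 °C) with F2 would give the saturated ester directly, returning to the route at 13.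

**Step 13.** Three failure processes are possible: incomplete cleavage of the aliphatic benzyl ether, loss of the ring B methyl ether through boron chelation by the newly freed catechol, or Friedel–Crafts benzylation of the electron-rich rings if cation trapping is inefficient. Fallback: starting from 24, reductive cleavage by hydrogenolysis (H2, Pd/C, EtOAc/THF, rt) would replace the Lewis-acid cleavage and give 25 directly. The C3 aldehyde is a vinylogous formate and should be reduced only slowly. This fallback passes through no new compound (none, F0).

## Further compounds

F1 | step 2 | ethyl (E)-4-chloro-2-(furan-3-ylmethylidene)-4-oxobutanoate | CCOC(=O)/C(CC(Cl)=O)=C/c1ccoc1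
F2 | step 6 | 5-(bromomethyl)-7-methoxybenzofuran | COc1cc(CBr)cc2ccoc12
F3 | step 11 | 2-{5-[3-(benzyloxy)propyl]-7-methoxybenzofuran-2-yl}-4,4,5,5-tetramethyl-1,3,2-dioxaborolane | COc1cc(CCCOCc3ccccc3)cc2cc(B3OC(C)(C)C(C)(C)O3)oc12
F4 | step 12 | 2-[3,4-bis(benzyloxy)-5-methoxyphenyl]-5-[3-(benzyloxy)propyl]-3-bromo-7-methoxybenzofuran | COc1cc(-c2oc3c(OC)cc(CCCOCc4ccccc4)cc3c2Br)cc(OCc2ccccc2)c1OCc1ccccc1
F0 | step 13 | none | none
A1 | alternative 1 | 2-[3,4-bis(benzyloxy)-5-methoxyphenyl]-5-[3-(tert-butyldimethylsilyloxy)propyl]-3-(dimethoxymethyl)-7-methoxy-2-(4,4,5,5-tetramethyl-1,3,2-dioxaborolan-2-yl)-2,3-dihydrobenzofuran (racemic, aryl and acetal trans, one enantiomer drawn) | COC(OC)[C@@H]1c2cc(CCCO[Si](C)(C)C(C)(C)C)cc(OC)c2O[C@@]1(B1OC(C)(C)C(C)(C)O1)c1cc(OC)c(OCc2ccccc2)c(OCc2ccccc2)c1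
A2 | alternative 1 | 2-[3,4-bis(benzyloxy)-5-methoxyphenyl]-4,4,5,5-tetramethyl-1,3,2-dioxaborolane | COc1cc(B2OC(C)(C)C(C)(C)O2)cc(OCc2ccccc2)c1OCc1ccccc1
A3 | alternative 1 | tert-butyl[3-(7-methoxybenzofuran-5-yl)propoxy]dimethylsilane | COc1cc(CCCO[Si](C)(C)C(C)(C)C)cc2ccoc12
A4 | alternative 2 | 2-[3,4-bis(benzyloxy)-5-methoxyphenyl]-5-[3-(benzyloxy)propyl]-7-methoxy-3-(methoxymethyl)benzofuran | COCc1c(-c2cc(OC)c(OCc3ccccc3)c(OCc3ccccc3)c2)oc2c(OC)cc(CCCOCc3ccccc3)cc12
A5 | alternative 2 | 1,2-bis(benzyloxy)-5-({5-[3-(benzyloxy)propyl]-3-methoxy-2-(methoxymethoxy)phenyl}ethynyl)-3-methoxybenzene | COCOc1c(OC)cc(CCCOCc2ccccc2)cc1C#Cc1cc(OC)c(OCc2ccccc2)c(OCc2ccccc2)c1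
A6 | alternative 3 | {5-[3-(benzyloxy)propyl]benzofuran-7-yloxy}(tert-butyl)dimethylsilane | CC(C)(C)[Si](C)(C)Oc1cc(CCCOCc2ccccc2)cc2ccoc12
A7 | alternative 3 | tert-butyl[(1-{3-[(E)-5-(benzyloxy)pent-1-en-1-yl]furan-2-yl}ethenyl)oxy]dimethylsilane | C=C(O[Si](C)(C)C(C)(C)C)c1occc1/C=C/CCCOCc1ccccc1
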